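**Plan**

Numbering (briarane): ring A = C1, C10, C11 (methyl C20), C12, C13, C14; ten-membered ring = C1–C10; butenolide = O, C7, C8, C17 (methyl C18), C19.
Enabling feature: quaternary C1 lies between two oxygenated carbons (C2, C14) and C11 is 1,4 to C14 in ring A. Ring A is therefore the adduct of a 2-oxidodiene C12=C13–C14(O)=C1 (an α-methyl β-keto ester that carries a vinyl ketone) and a nitro-activated C10=C11 olefin.
Cuts, in retrosynthetic order: C7–C8 plus the lactone C–O bond (Nozaki–Hiyama–Kishi macrocyclisation/lactonisation), C3–C4 (enolate allylation), C2–C3 (ester to methyl ketone), then C1–C10 and C11–C12 of ring A together (Michael/Michael annulation).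
Forward: ring A first; nitro → C11 ketone → enol triflate → methyl-bearing C11=C12 olefin; chain growth at C2; Evans–Tishchenko reduction sets C2 and tells the two esters apart; C8 aldehyde → β-keto ester → (Z)-enol triflate; the ten-membered ring and the butenolide close last, in one step.
Stereochemistry: C10 from the chiral thiourea catalyst; C1 from the endo-like approach of the hydrogen-bonded Z-enol; C14 from equatorial hydride attack; C2 from C14–OH-directed hydride transfer (1,3-anti); C7 from macrocyclic substrate control; both Z olefins from Still–Gennari olefination and chelate-controlled enol triflation.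
Helpers removed later: the nitro group (activates C10=C11, supplies the C11 nucleophile, leaves as nitrite), the C14 ketone oxidation level, and the TES, TBDPS and PMB ethers.

Key step: step 4

Assumption: aldehydes 6 and 22 and phosphonate 23 are taken as commercial, and the (S,S)-thiourea is assigned by analogy with its usual facial sense on nitroalkenes (the (R,R)-enantiomer is used if the sense proves opposite).

**Step 1**
Reactants: 1 methyl propanoate; 2 acrolein
Product: 4 methyl 3-hydroxy-2-methylpent-4-enoate (racemic diastereomer mixture), via lithium enolate 3 (not isolated)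
Conditions: LiN(i-Pr)2, THF, −78 °C; then 2, −78 °C
Reagents that add atoms: none
Why: The kinetic lithium ester enolate adds 1,2 to acrolein at low temperature (aldol addition), and both new stereocentres are erased in steps 2 and 4, so the diastereomer mixture is immaterial.

**Step 2**
Reactants: 4 methyl 3-hydroxy-2-methylpent-4-enoate
Product: 5 methyl 2-methyl-3-oxopent-4-enoate (used at once)
Conditions: Dess–Martin periodinane, CH2Cl2, 0 °C
Reagents that add atoms: none
Why: Dess–Martin oxidation of the allylic β-hydroxy ester gives the vinyl ketone β-keto ester under neutral, non-aqueous conditions that should limit its polymerisation.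

**Step 3**
Reactants: 6 3-[(tert-butyldiphenylsilyl)oxy]propanal; 7 nitromethane
Product: 10 (E)-tert-butyl[(4-nitrobut-3-en-1-yl)oxy]diphenylsilane, via nitro alcohol 8 (not isolated), via mesylate 9 (not isolated)
Conditions: Et3N (0.1 equiv), MeNO2, 0 °C to rt; then MsCl, Et3N, CH2Cl2, −20 to 0 °C
Reagents that add atoms: none
Why: Henry addition followed by mesylation and E1cB elimination should give the conjugated (E)-nitroalkene, the thermodynamically favoured isomer.

**Step 4**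
Reactants: 5 methyl 2-methyl-3-oxopent-4-enoate; 10 (E)-tert-butyl[(4-nitrobut-3-en-1-yl)oxy]diphenylsilane
Product: 12 methyl (1R,2R,3R)-2-{2-[(tert-butyldiphenylsilyl)oxy]ethyl}-1-methyl-3-nitro-6-oxocyclohexane-1-carboxylate, via acyclic Michael adduct 11 (not isolated)
Conditions: 1-[3,5-bis(trifluoromethyl)phenyl]-3-[(1S,2S)-2-(dimethylamino)cyclohexyl]thiourea (10 mol %), toluene, −20 °C to rt, slow addition of 5; then 1,1,3,3-tetramethylguanidine (20 mol %), 0 °C
Reagents that add atoms: none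
Why: The amine of the bifunctional thiourea enolises 5 while the thiourea binds the nitro group of 10, so the enol carbon C1 adds to C10 (Michael addition, 11); tetramethylguanidine then forms the nitronate of 11, whose carbon C11 adds to the terminal vinyl ketone carbon C12 (second Michael addition), the whole being an anionic [4+2] annulation. The closest known reaction types are thiourea-catalysed additions of 2-substituted β-keto esters to nitroalkenes and the Michael/Michael annulation of γ,δ-unsaturated β-keto esters with nitroalkenes to 4-nitrocyclohexanones. Ring A (C1, C10, C11, C12, C13, C14) closes by a 6-endo-trig attack of the nitronate carbon on the enone. C10 is set by the catalyst, which should expose one face of the nitroalkene; C1 should follow from the synclinal, endo-like approach of the hydrogen-bonded Z-enol, which places the C1 methyl cis and the ester trans to the C9 side chain; C11 is epimerisable, should settle with nitro equatorial, and is erased in step 6. The step needs chemoselectivity for the nitroalkene over the donor's own vinyl ketone, which thiourea activation of 10 and slow addition of 5 should secure, and regioselectivity, which the polarity of the nitroalkene fixes (C10 electrophilic, C11 nucleophilic).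

**Step 5**
Reactants: 12 nitro keto ester
Product: 14 methyl (1R,2R,3R,6S)-2-{2-[(tert-butyldiphenylsilyl)oxy]ethyl}-1-methyl-3-nitro-6-[(triethylsilyl)oxy]cyclohexane-1-carboxylate, via lithium alkoxide 13 (not isolated)
Conditions: LiBH(s-Bu)3 (1.2 equiv), THF, −78 °C; then Et3SiOTf, −78 to 0 °C
Reagents that add atoms: triethylsilyl trifluoromethanesulfonate, CC[Si](CC)(CC)OS(=O)(=O)C(F)(F)F
Why: The bulky hydride should attack the C14 ketone along the equatorial path (the axial path is blocked by the axial hydrogens at C10 and C12), giving the axial C14 alkoxide cis to the ester as in reductions of 4,4-dimethyl-3-keto steroids, and the alkoxide is silylated in the same flask.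

**Step 6**
Reactants: 14 nitro silyl ether
Product: 16 methyl (1R,2R,6S)-2-{2-[(tert-butyldiphenylsilyl)oxy]ethyl}-1-methyl-3-oxo-6-[(triethylsilyl)oxy]cyclohexane-1-carboxylate, via sodium nitronate 15 (not isolated)
Conditions: NaOMe (1.0 equiv), MeOH, 0 °C; then O3, CH2Cl2/MeOH, −78 °C; N2 purge
Reagents that add atoms: ozone, [O-][O+]=O
Why: Nef reaction in its ozonolytic form cleaves the nitronate C=N bond to the C11 ketone and nitrite, and one equivalent of base at low temperature should leave the silyl ethers, the ester and the epimerisable C10 centre untouched.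

**Step 7**
Reactants: 16 C11 ketone
Product: 18 methyl (1R,2R,6S)-2-{2-[(tert-butyldiphenylsilyl)oxy]ethyl}-1-methyl-6-[(triethylsilyl)oxy]-3-{[(trifluoromethyl)sulfonyl]oxy}cyclohex-3-ene-1-carboxylate, via potassium enolate 17 (not isolated)
Conditions: KN(SiMe3)2, THF, −78 °C; then PhNTf2, −78 to −40 °C
Reagents that add atoms: N-phenylbis(trifluoromethanesulfonimide), O=S(=O)(N(c1ccccc1)S(=O)(=O)C(F)(F)F)C(F)(F)F
Why: Kinetic deprotonation by the hindered amide should occur at the C12 methylene and not at the tertiary, neopentyl-type C10–H, and O-triflation fixes the C11=C12 enol triflate without equilibrating C10.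

**Step 8**
Reactants: 18 enol triflate
Product: 19 methyl (1R,2S,6S)-2-{2-[(tert-butyldiphenylsilyl)oxy]ethyl}-1,3-dimethyl-6-[(triethylsilyl)oxy]cyclohex-3-ene-1-carboxylate
Conditions: MeMgBr, Fe(acac)3 (10 mol %), THF/NMP, −30 °C
Reagents that add atoms: methylmagnesium bromide, C[Mg]Br
Why: Iron-catalysed cross-coupling of alkenyl triflates with MeMgBr is fast at low temperature and tolerates the hindered ester, installing the C20 methyl on the C11=C12 olefin.

**Step 9**
Reactants: 19 methyl ester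
Product: 21 1-[(1R,2S,6S)-2-{2-[(tert-butyldiphenylsilyl)oxy]ethyl}-1,3-dimethyl-6-[(triethylsilyl)oxy]cyclohex-3-en-1-yl]ethan-1-one, via silylmethyl ketone 20 (not isolated)
Conditions: Me3SiCH2Li (3 equiv), pentane/THF, 0 °C to rt; then MeOH, rt
Reagents that add atoms: (trimethylsilyl)methyllithium, [Li]C[Si](C)(C)C
Why: Me3SiCH2Li adds once to the hindered ester, the α-silyl ketone is enolised by a second equivalent (which blocks over-addition) and methanol protodesilylates it to the methyl ketone (ester to methyl ketone conversion).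

**Step 10**
Reactants: 22 2-[(4-methoxybenzyl)oxy]acetaldehyde; 23 ethyl 2-[bis(2,2,2-trifluoroethoxy)phosphoryl]propanoate
Product: 25 ethyl (Z)-4-[(4-methoxybenzyl)oxy]-2-methylbut-2-enoate, via phosphonate carbanion 24 (not isolated)
Conditions: KN(SiMe3)2, 18-crown-6, THF, −78 °C
Reagents that add atoms: none
Why: Still–Gennari olefination with the trifluoroethyl phosphonate under dissociating conditions should give the (Z)-trisubstituted enoate under kinetic control.

**Step 11**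
Reactants: 25 (Z)-enoate
Product: 26 (Z)-4-[(4-methoxybenzyl)oxy]-2-methylbut-2-en-1-ol
Conditions: i-Bu2AlH (2.2 equiv), CH2Cl2, −78 °C; aq potassium sodium tartrate
Reagents that add atoms: none
Why: i-Bu2AlH reduces the conjugated ester to the allylic alcohol without changing the olefin geometry or the PMB ether (ester reduction).

**Step 12**
Reactants: 26 (Z)-allylic alcohol
Product: 27 (Z)-1-bromo-4-[(4-methoxybenzyl)oxy]-2-methylbut-2-ene (used fresh)
Conditions: CBr4, PPh3, CH2Cl2, 0 °C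
Reagents that add atoms: carbon tetrabromide, BrC(Br)(Br)Br
Why: Appel bromination converts the primary allylic alcohol to the bromide under neutral conditions with retention of the Z geometry.

**Step 13**
Reactants: 21 methyl ketone; 27 (Z)-allylic bromide
Product: 29 (Z)-1-[(1R,2S,6S)-2-{2-[(tert-butyldiphenylsilyl)oxy]ethyl}-1,3-dimethyl-6-[(triethylsilyl)oxy]cyclohex-3-en-1-yl]-6-[(4-methoxybenzyl)oxy]-4-methylhex-4-en-1-one, via lithium enolate 28 (not isolated)
Conditions: LiN(i-Pr)2, THF, −78 °C; then 27, DMPU, −78 to −30 °C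
Reagents that add atoms: none
Why: The ketone has α-hydrogens only at C3, so a single enolate forms and is C-alkylated by the reactive allylic bromide (SN2 enolate alkylation), making the C3–C4 bond.

**Step 14**
Reactants: 29 TES-protected ketone
Product: 30 (Z)-1-[(1R,2S,6S)-2-{2-[(tert-butyldiphenylsilyl)oxy]ethyl}-6-hydroxy-1,3-dimethylcyclohex-3-en-1-yl]-6-[(4-methoxybenzyl)oxy]-4-methylhex-4-en-1-one
Conditions: PPTS, MeOH/CH2Cl2, rt
Reagents that add atoms: none
Why: Mild acid-catalysed methanolysis removes the triethylsilyl ether while the far more acid-stable tert-butyldiphenylsilyl ether and the PMB ether persist (selective desilylation).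

**Step 15**
Reactants: 30 β-hydroxy ketone
Product: 31 (1S,5S,6S)-5-{2-[(tert-butyldiphenylsilyl)oxy]ethyl}-6-{(1S,4Z)-1-hydroxy-6-[(4-methoxybenzyl)oxy]-4-methylhex-4-en-1-yl}-4,6-dimethylcyclohex-3-en-1-yl acetate
Conditions: SmI2 (0.3 equiv), CH3CHO (10 equiv), THF, −10 °C
Reagents that add atoms: acetaldehyde, CC=O
Why: In the Evans–Tishchenko reduction the C14 hydroxyl forms a samarium-bound hemiacetal with acetaldehyde and passes its hydride to the C2 ketone through a chair transition state with the C3 chain equatorial, which should give the 1,3-anti (2S) alcohol and leave the acetyl group on O14.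

**Step 16**
Reactants: 31 hydroxy acetate
Product: 32 (1S,5S,6S)-5-{2-[(tert-butyldiphenylsilyl)oxy]ethyl}-6-{(1S,4Z)-6-[(4-methoxybenzyl)oxy]-4-methyl-1-(propanoyloxy)hex-4-en-1-yl}-4,6-dimethylcyclohex-3-en-1-yl acetate
Conditions: (EtCO)2O, DMAP, Et3N, CH2Cl2, rt
Reagents that add atoms: propanoic anhydride, CCC(=O)OC(=O)CC
Why: DMAP-catalysed acylation of the only free (C2) hydroxyl gives the propanoate, and prompt acylation should forestall acetyl migration from O14 (esterification).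

**Step 17**
Reactants: 32 diester silyl ether
Product: 33 (1S,5S,6S)-5-(2-hydroxyethyl)-6-{(1S,4Z)-6-[(4-methoxybenzyl)oxy]-4-methyl-1-(propanoyloxy)hex-4-en-1-yl}-4,6-dimethylcyclohex-3-en-1-yl acetate
Conditions: HF·pyridine, pyridine, THF, rt
Reagents that add atoms: none
Why: Buffered HF·pyridine cleaves the primary silyl ether and leaves both esters and the PMB ether intact (desilylation).

**Step 18**
Reactants: 33 primary alcohol
Product: 34 (1S,5S,6S)-6-{(1S,4Z)-6-[(4-methoxybenzyl)oxy]-4-methyl-1-(propanoyloxy)hex-4-en-1-yl}-4,6-dimethyl-5-(2-oxoethyl)cyclohex-3-en-1-yl acetate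
Conditions: Dess–Martin periodinane, CH2Cl2, 0 °C to rt
Reagents that add atoms: none
Why: Dess–Martin oxidation takes the primary alcohol to the C8 aldehyde under neutral conditions without touching esters, olefins or the PMB ether.

**Step 19**
Reactants: 35 methyl 2-methyl-3-oxobutanoate
Product: 36 methyl 2-diazopropanoate
Conditions: 4-acetamidobenzenesulfonyl azide, DBU, MeCN, 0 °C to rt
Reagents that add atoms: 4-acetamidobenzenesulfonyl azide, CC(=O)Nc1ccc(cc1)S(=O)(=O)N=[N+]=[N-]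
Why: Deacylative diazo transfer (Regitz type): the enolate attacks the sulfonyl azide and the acetyl group is lost to the sulfonamide, giving the 2-diazo ester.

**Step 20**
Reactants: 34 C8 aldehyde; 36 methyl 2-diazopropanoate
Product: 37 methyl 4-[(1S,5S,6S)-5-acetoxy-6-{(1S,4Z)-6-[(4-methoxybenzyl)oxy]-4-methyl-1-(propanoyloxy)hex-4-en-1-yl}-2,6-dimethylcyclohex-2-en-1-yl]-2-methyl-3-oxobutanoate (epimers at C-2 of the butanoate)
Conditions: Sc(OTf)3 (10 mol %), CH2Cl2, −40 °C to rt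
Reagents that add atoms: none
Why: Roskamp homologation: Lewis-acid-promoted addition of the diazo ester to the aliphatic aldehyde, 1,2-hydride shift and loss of N2 give the α-methyl β-keto ester, whose α-centre becomes sp2 in step 21.

**Step 21**
Reactants: 37 β-keto ester
Product: 39 methyl (2Z)-4-[(1S,5S,6S)-5-acetoxy-6-{(1S,4Z)-6-[(4-methoxybenzyl)oxy]-4-methyl-1-(propanoyloxy)hex-4-en-1-yl}-2,6-dimethylcyclohex-2-en-1-yl]-2-methyl-3-{[(trifluoromethyl)sulfonyl]oxy}but-2-enoate, via sodium enolate 38 (not isolated)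
Conditions: NaH (1.05 equiv), THF, 0 °C; then PhNTf2, 0 °C to rt
Reagents that add atoms: N-phenylbis(trifluoromethanesulfonimide), O=S(=O)(N(c1ccccc1)S(=O)(=O)C(F)(F)F)C(F)(F)F
Why: Only the β-keto ester is acidic enough for one equivalent of NaH, its sodium enolate is chelated (Z), and O-triflation should give the (Z)-enol triflate with the triflate cis to C19, as lactonisation needs.

**Step 22**
Reactants: 39 (Z)-enol triflate PMB ether
Product: 40 methyl (2Z)-4-[(1S,5S,6S)-5-acetoxy-6-{(1S,4Z)-6-hydroxy-4-methyl-1-(propanoyloxy)hex-4-en-1-yl}-2,6-dimethylcyclohex-2-en-1-yl]-2-methyl-3-{[(trifluoromethyl)sulfonyl]oxy}but-2-enoate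
Conditions: DDQ, CH2Cl2/pH 7 buffer, 0 °C
Reagents that add atoms: none
Why: DDQ oxidises the electron-rich PMB ether to the oxocarbenium ion, which water hydrolyses, freeing the allylic alcohol without touching esters or the enol triflate (oxidative PMB cleavage).

**Step 23**
Reactants: 40 allylic alcohol
Product: 41 methyl (2Z)-4-[(1S,5S,6S)-5-acetoxy-2,6-dimethyl-6-{(1S,4Z)-4-methyl-6-oxo-1-(propanoyloxy)hex-4-en-1-yl}cyclohex-2-en-1-yl]-2-methyl-3-{[(trifluoromethyl)sulfonyl]oxy}but-2-enoate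
Conditions: Dess–Martin periodinane, pyridine, CH2Cl2, 0 °C
Reagents that add atoms: none
Why: Buffered Dess–Martin oxidation should give the (Z)-enal without isomerising the trisubstituted olefin.

**Step 24**
Reactants: 41 enol triflate (Z)-enal
Product: 43 CNP0112230.2 (target), via hydroxy ester 42 (not isolated)
Conditions: CrCl2 (10 equiv), NiCl2 (0.1 equiv), degassed DMF, 0.002 M, rt
Reagents that add atoms: none
Why: In the Nozaki–Hiyama–Kishi reaction zerovalent nickel inserts into the alkenyl triflate, transmetalation gives an alkenylchromium that adds 1,2 to the aldehyde at high dilution to close the ten-membered ring (C7–C8), the chromium alkoxide then attacks the cis ester to form the butenolide, and C7 is set by the conformation of the forming trans-fused ring (substrate control).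

**Compound list**

1 | methyl propanoate | CCC(=O)OC | starting material
2 | acrolein | C=CC=O | starting material
3 | lithium (E)-enolate of methyl propanoate | C/C=C(\OC)[O-].[Li+] | intermediate
4 | methyl 3-hydroxy-2-methylpent-4-enoate (racemic diastereomer mixture) | C=CC(O)C(C)C(=O)OC | intermediate
5 | methyl 2-methyl-3-oxopent-4-enoate (racemic, enolisable) | C=CC(=O)C(C)C(=O)OC | intermediate
6 | 3-[(tert-butyldiphenylsilyl)oxy]propanal | CC(C)(C)[Si](c1ccccc1)(c1ccccc1)OCCC=O | starting material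
7 | nitromethane | C[N+](=O)[O-] | starting material
8 | 4-[(tert-butyldiphenylsilyl)oxy]-1-nitrobutan-2-ol (racemic) | CC(C)(C)[Si](c1ccccc1)(c1ccccc1)OCCC(O)C[N+](=O)[O-] | intermediate
9 | 4-[(tert-butyldiphenylsilyl)oxy]-1-nitrobutan-2-yl methanesulfonate (racemic) | CC(C)(C)[Si](c1ccccc1)(c1ccccc1)OCCC(OS(C)(=O)=O)C[N+](=O)[O-] | intermediate
10 | (E)-tert-butyl[(4-nitrobut-3-en-1-yl)oxy]diphenylsilane | CC(C)(C)[Si](c1ccccc1)(c1ccccc1)OCC/C=C/[N+](=O)[O-] | intermediate
11 | methyl (2R,3R)-5-[(tert-butyldiphenylsilyl)oxy]-2-methyl-3-(nitromethyl)-2-(prop-2-enoyl)pentanoate | CC(C)(C)[Si](c1ccccc1)(c1ccccc1)OCC[C@@H](C[N+](=O)[O-])[C@@](C)(C(=O)OC)C(=O)C=C | intermediate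
12 | methyl (1R,2R,3R)-2-{2-[(tert-butyldiphenylsilyl)oxy]ethyl}-1-methyl-3-nitro-6-oxocyclohexane-1-carboxylate | CC(C)(C)[Si](c1ccccc1)(c1ccccc1)OCC[C@H]1[C@H]([N+](=O)[O-])CCC(=O)[C@]1(C)C(=O)OC | intermediate
13 | lithium alkoxide of the (6S)-alcohol from 12 (axial O, cis to the ester) | CC(C)(C)[Si](c1ccccc1)(c1ccccc1)OCC[C@H]1[C@H]([N+](=O)[O-])CC[C@H]([O-])[C@]1(C)C(=O)OC.[Li+] | intermediate
14 | methyl (1R,2R,3R,6S)-2-{2-[(tert-butyldiphenylsilyl)oxy]ethyl}-1-methyl-3-nitro-6-[(triethylsilyl)oxy]cyclohexane-1-carboxylate | CC(C)(C)[Si](c1ccccc1)(c1ccccc1)OCC[C@H]1[C@H]([N+](=O)[O-])CC[C@H](O[Si](CC)(CC)CC)[C@]1(C)C(=O)OC | intermediate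
15 | sodium nitronate of 14 | CC(C)(C)[Si](c1ccccc1)(c1ccccc1)OCC[C@H]1C(=[N+]([O-])[O-])CC[C@H](O[Si](CC)(CC)CC)[C@]1(C)C(=O)OC.[Na+] | intermediate
16 | methyl (1R,2R,6S)-2-{2-[(tert-butyldiphenylsilyl)oxy]ethyl}-1-methyl-3-oxo-6-[(triethylsilyl)oxy]cyclohexane-1-carboxylate | CC(C)(C)[Si](c1ccccc1)(c1ccccc1)OCC[C@H]1C(=O)CC[C@H](O[Si](CC)(CC)CC)[C@]1(C)C(=O)OC | intermediate
17 | potassium C11=C12 enolate of 16 | CC(C)(C)[Si](c1ccccc1)(c1ccccc1)OCC[C@H]1C([O-])=CC[C@H](O[Si](CC)(CC)CC)[C@]1(C)C(=O)OC.[K+] | intermediate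
18 | methyl (1R,2R,6S)-2-{2-[(tert-butyldiphenylsilyl)oxy]ethyl}-1-methyl-6-[(triethylsilyl)oxy]-3-{[(trifluoromethyl)sulfonyl]oxy}cyclohex-3-ene-1-carboxylate | CC(C)(C)[Si](c1ccccc1)(c1ccccc1)OCC[C@H]1C(OS(=O)(=O)C(F)(F)F)=CC[C@H](O[Si](CC)(CC)CC)[C@]1(C)C(=O)OC | intermediate
19 | methyl (1R,2S,6S)-2-{2-[(tert-butyldiphenylsilyl)oxy]ethyl}-1,3-dimethyl-6-[(triethylsilyl)oxy]cyclohex-3-ene-1-carboxylate | CC(C)(C)[Si](c1ccccc1)(c1ccccc1)OCC[C@H]1C(C)=CC[C@H](O[Si](CC)(CC)CC)[C@]1(C)C(=O)OC | intermediate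
20 | 1-[(1R,2S,6S)-2-{2-[(tert-butyldiphenylsilyl)oxy]ethyl}-1,3-dimethyl-6-[(triethylsilyl)oxy]cyclohex-3-en-1-yl]-2-(trimethylsilyl)ethan-1-one (present as its lithium enolate) | CC(C)(C)[Si](c1ccccc1)(c1ccccc1)OCC[C@H]1C(C)=CC[C@H](O[Si](CC)(CC)CC)[C@]1(C)C(=O)C[Si](C)(C)C | intermediate
21 | 1-[(1R,2S,6S)-2-{2-[(tert-butyldiphenylsilyl)oxy]ethyl}-1,3-dimethyl-6-[(triethylsilyl)oxy]cyclohex-3-en-1-yl]ethan-1-one | CC(C)(C)[Si](c1ccccc1)(c1ccccc1)OCC[C@H]1C(C)=CC[C@H](O[Si](CC)(CC)CC)[C@]1(C)C(C)=O | intermediate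
22 | 2-[(4-methoxybenzyl)oxy]acetaldehyde | O=CCOCc1ccc(OC)cc1 | starting material
23 | ethyl 2-[bis(2,2,2-trifluoroethoxy)phosphoryl]propanoate | CCOC(=O)C(C)P(=O)(OCC(F)(F)F)OCC(F)(F)F | starting material
24 | potassium salt of the carbanion of 23 | CCOC(=O)[C-](C)P(=O)(OCC(F)(F)F)OCC(F)(F)F.[K+] | intermediate
25 | ethyl (Z)-4-[(4-methoxybenzyl)oxy]-2-methylbut-2-enoate | CCOC(=O)/C(C)=C\COCc1ccc(OC)cc1 | intermediate
26 | (Z)-4-[(4-methoxybenzyl)oxy]-2-methylbut-2-en-1-ol | OC/C(C)=C\COCc1ccc(OC)cc1 | intermediate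
27 | (Z)-1-bromo-4-[(4-methoxybenzyl)oxy]-2-methylbut-2-ene | BrC/C(C)=C\COCc1ccc(OC)cc1 | intermediate
28 | lithium enolate of 21 | CC(C)(C)[Si](c1ccccc1)(c1ccccc1)OCC[C@H]1C(C)=CC[C@H](O[Si](CC)(CC)CC)[C@]1(C)C([O-])=C.[Li+] | intermediate
29 | (Z)-1-[(1R,2S,6S)-2-{2-[(tert-butyldiphenylsilyl)oxy]ethyl}-1,3-dimethyl-6-[(triethylsilyl)oxy]cyclohex-3-en-1-yl]-6-[(4-methoxybenzyl)oxy]-4-methylhex-4-en-1-one | CC(C)(C)[Si](c1ccccc1)(c1ccccc1)OCC[C@H]1C(C)=CC[C@H](O[Si](CC)(CC)CC)[C@]1(C)C(=O)CC/C(C)=C\COCc1ccc(OC)cc1 | intermediate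
30 | (Z)-1-[(1R,2S,6S)-2-{2-[(tert-butyldiphenylsilyl)oxy]ethyl}-6-hydroxy-1,3-dimethylcyclohex-3-en-1-yl]-6-[(4-methoxybenzyl)oxy]-4-methylhex-4-en-1-one | CC(C)(C)[Si](c1ccccc1)(c1ccccc1)OCC[C@H]1C(C)=CC[C@H](O)[C@]1(C)C(=O)CC/C(C)=C\COCc1ccc(OC)cc1 | intermediate
31 | (1S,5S,6S)-5-{2-[(tert-butyldiphenylsilyl)oxy]ethyl}-6-{(1S,4Z)-1-hydroxy-6-[(4-methoxybenzyl)oxy]-4-methylhex-4-en-1-yl}-4,6-dimethylcyclohex-3-en-1-yl acetate | CC(C)(C)[Si](c1ccccc1)(c1ccccc1)OCC[C@H]1C(C)=CC[C@H](OC(C)=O)[C@]1(C)[C@@H](O)CC/C(C)=C\COCc1ccc(OC)cc1 | intermediate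
32 | (1S,5S,6S)-5-{2-[(tert-butyldiphenylsilyl)oxy]ethyl}-6-{(1S,4Z)-6-[(4-methoxybenzyl)oxy]-4-methyl-1-(propanoyloxy)hex-4-en-1-yl}-4,6-dimethylcyclohex-3-en-1-yl acetate | CC(C)(C)[Si](c1ccccc1)(c1ccccc1)OCC[C@H]1C(C)=CC[C@H](OC(C)=O)[C@]1(C)[C@@H](OC(=O)CC)CC/C(C)=C\COCc1ccc(OC)cc1 | intermediate
33 | (1S,5S,6S)-5-(2-hydroxyethyl)-6-{(1S,4Z)-6-[(4-methoxybenzyl)oxy]-4-methyl-1-(propanoyloxy)hex-4-en-1-yl}-4,6-dimethylcyclohex-3-en-1-yl acetate | OCC[C@H]1C(C)=CC[C@H](OC(C)=O)[C@]1(C)[C@@H](OC(=O)CC)CC/C(C)=C\COCc1ccc(OC)cc1 | intermediate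
34 | (1S,5S,6S)-6-{(1S,4Z)-6-[(4-methoxybenzyl)oxy]-4-methyl-1-(propanoyloxy)hex-4-en-1-yl}-4,6-dimethyl-5-(2-oxoethyl)cyclohex-3-en-1-yl acetate | O=CC[C@H]1C(C)=CC[C@H](OC(C)=O)[C@]1(C)[C@@H](OC(=O)CC)CC/C(C)=C\COCc1ccc(OC)cc1 | intermediate
35 | methyl 2-methyl-3-oxobutanoate | CC(=O)C(C)C(=O)OC | starting material
36 | methyl 2-diazopropanoate | COC(=O)C(C)=[N+]=[N-] | intermediate
37 | methyl 4-[(1S,5S,6S)-5-acetoxy-6-{(1S,4Z)-6-[(4-methoxybenzyl)oxy]-4-methyl-1-(propanoyloxy)hex-4-en-1-yl}-2,6-dimethylcyclohex-2-en-1-yl]-2-methyl-3-oxobutanoate (epimers at C-2 of the butanoate) | COC(=O)C(C)C(=O)C[C@H]1C(C)=CC[C@H](OC(C)=O)[C@]1(C)[C@@H](OC(=O)CC)CC/C(C)=C\COCc1ccc(OC)cc1 | intermediate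
38 | sodium (Z)-enolate of 37 | COC(=O)/C(C)=C([O-])/C[C@H]1C(C)=CC[C@H](OC(C)=O)[C@]1(C)[C@@H](OC(=O)CC)CC/C(C)=C\COCc1ccc(OC)cc1.[Na+] | intermediate
39 | methyl (2Z)-4-[(1S,5S,6S)-5-acetoxy-6-{(1S,4Z)-6-[(4-methoxybenzyl)oxy]-4-methyl-1-(propanoyloxy)hex-4-en-1-yl}-2,6-dimethylcyclohex-2-en-1-yl]-2-methyl-3-{[(trifluoromethyl)sulfonyl]oxy}but-2-enoate | COC(=O)/C(C)=C(OS(=O)(=O)C(F)(F)F)/C[C@H]1C(C)=CC[C@H](OC(C)=O)[C@]1(C)[C@@H](OC(=O)CC)CC/C(C)=C\COCc1ccc(OC)cc1 | intermediate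
40 | methyl (2Z)-4-[(1S,5S,6S)-5-acetoxy-6-{(1S,4Z)-6-hydroxy-4-methyl-1-(propanoyloxy)hex-4-en-1-yl}-2,6-dimethylcyclohex-2-en-1-yl]-2-methyl-3-{[(trifluoromethyl)sulfonyl]oxy}but-2-enoate | COC(=O)/C(C)=C(OS(=O)(=O)C(F)(F)F)/C[C@H]1C(C)=CC[C@H](OC(C)=O)[C@]1(C)[C@@H](OC(=O)CC)CC/C(C)=C\CO | intermediate
41 | methyl (2Z)-4-[(1S,5S,6S)-5-acetoxy-2,6-dimethyl-6-{(1S,4Z)-4-methyl-6-oxo-1-(propanoyloxy)hex-4-en-1-yl}cyclohex-2-en-1-yl]-2-methyl-3-{[(trifluoromethyl)sulfonyl]oxy}but-2-enoate | COC(=O)/C(C)=C(OS(=O)(=O)C(F)(F)F)/C[C@H]1C(C)=CC[C@H](OC(C)=O)[C@]1(C)[C@@H](OC(=O)CC)CC/C(C)=C\C=O | intermediate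
42 | ten-membered-ring hydroxy ester: C7–C8 bond closed, (7S)-hydroxyl free, exocyclic (Z)-C8=C17(CH3)CO2CH3 unit not yet lactonised (present as its chromium alkoxide) | COC(=O)/C(C)=C1/C[C@H]2C(C)=CC[C@H](OC(C)=O)[C@]2(C)[C@@H](OC(=O)CC)CC/C(C)=C\[C@@H]1O | intermediate
43 | CNP0112230.2 (14-acetoxy-2-propanoyloxy briarane butenolide) | CCC(=O)O[C@H]1CC/C(C)=C\[C@@H]2OC(=O)C(C)=C2C[C@H]2C(C)=CC[C@H](OC(C)=O)[C@]12C | target

**Step count and risks**

Total: 24 steps. Longest linear sequence: 19 steps (steps 1, 2, 4–9, 13–18, 20–24).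

Step 4. What may go wrong: the vinyl ketone donor 5 may oligomerise by self-Michael addition before it meets 10, and the quaternary centre C1 may form with poor diastereocontrol. The fallback sets out from 5 and returns at 12. Thiophenol is added to 5 (Et3N cat., CH2Cl2) to give the sulfide-masked donor methyl 2-methyl-3-oxo-5-(phenylsulfanyl)pentanoate F1, which cannot act as an acceptor. The same thiourea-catalysed Michael addition of F1 to 10 should give methyl (2R,3R)-5-[(tert-butyldiphenylsilyl)oxy]-2-methyl-3-(nitromethyl)-2-[3-(phenylsulfanyl)propanoyl]pentanoate F2, whose C1 epimers can be separated at this acyclic stage. NaIO4 in aqueous methanol gives the sulfoxide methyl (2R,3R)-5-[(tert-butyldiphenylsilyl)oxy]-2-methyl-3-(nitromethyl)-2-[3-(phenylsulfinyl)propanoyl]pentanoate F3. Heating F3 in toluene over CaCO3 (sulfoxide syn-elimination) releases the vinyl ketone 11, and tetramethylguanidine closes ring A to 12.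

Step 24. What may go wrong: intermolecular coupling and protodemetalation may outrun closure of the strained ten-membered ring, and facial selectivity at C7 may be poor (the acidic butenolide γ-hydrogen at C7 would allow base equilibration of a wrong epimer). The fallback sets out from 39 and returns at 43. Miyaura borylation of 39 (bis(pinacolato)diboron, PdCl2(PPh3)2, PPh3, KOPh, toluene, 50 °C) should give, with retention of geometry, the alkenylboronate methyl (2E)-4-[(1S,5S,6S)-5-acetoxy-6-{(1S,4Z)-6-[(4-methoxybenzyl)oxy]-4-methyl-1-(propanoyloxy)hex-4-en-1-yl}-2,6-dimethylcyclohex-2-en-1-yl]-2-methyl-3-(4,4,5,5-tetramethyl-1,3,2-dioxaborolan-2-yl)but-2-enoate F4, a stable compound that can be purified. DDQ cleavage of the PMB ether gives the allylic alcohol methyl (2E)-4-[(1S,5S,6S)-5-acetoxy-6-{(1S,4Z)-6-hydroxy-4-methyl-1-(propanoyloxy)hex-4-en-1-yl}-2,6-dimethylcyclohex-2-en-1-yl]-2-methyl-3-(4,4,5,5-tetramethyl-1,3,2-dioxaborolan-2-yl)but-2-enoate F5. Buffered Dess–Martin oxidation gives the (Z)-enal methyl (2E)-4-[(1S,5S,6S)-5-acetoxy-2,6-dimethyl-6-{(1S,4Z)-4-methyl-6-oxo-1-(propanoyloxy)hex-4-en-1-yl}cyclohex-2-en-1-yl]-2-methyl-3-(4,4,5,5-tetramethyl-1,3,2-dioxaborolan-2-yl)but-2-enoate F6. [Rh(OH)(cod)]2 in aqueous dioxane at high dilution then moves the alkenyl group from boron to rhodium, and intramolecular 1,2-addition to the aldehyde gives 42, which lactonises to 43.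

Step 15. What may go wrong: hydride transfer to the hindered neopentyl-type ketone may be slow, and the acetyl group may migrate between O14 and O2 before step 16. The fallback sets out from 29 and returns at 32. Corey–Bakshi–Shibata reduction of 29 with the (R)-oxazaborolidine and BH3·SMe2 (reagent control, tertiary-alkyl versus primary-alkyl ketone) should give the (2S)-alcohol (1S,4Z)-1-[(1S,2S,6S)-2-{2-[(tert-butyldiphenylsilyl)oxy]ethyl}-1,3-dimethyl-6-[(triethylsilyl)oxy]cyclohex-3-en-1-yl]-6-[(4-methoxybenzyl)oxy]-4-methylhex-4-en-1-ol F7. Propanoic anhydride/DMAP gives its propanoate (1S,4Z)-1-[(1S,2S,6S)-2-{2-[(tert-butyldiphenylsilyl)oxy]ethyl}-1,3-dimethyl-6-[(triethylsilyl)oxy]cyclohex-3-en-1-yl]-6-[(4-methoxybenzyl)oxy]-4-methylhex-4-en-1-yl propanoate F8. PPTS in methanol removes the triethylsilyl group to give the C14 alcohol (1S,4Z)-1-[(1R,2S,6S)-2-{2-[(tert-butyldiphenylsilyl)oxy]ethyl}-6-hydroxy-1,3-dimethylcyclohex-3-en-1-yl]-6-[(4-methoxybenzyl)oxy]-4-methylhex-4-en-1-yl propanoate F9. Acetic anhydride/DMAP then gives 32.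

**Further compounds**

F1 | step 4 | methyl 2-methyl-3-oxo-5-(phenylsulfanyl)pentanoate | COC(=O)C(C)C(=O)CCSc1ccccc1
F2 | step 4 | methyl (2R,3R)-5-[(tert-butyldiphenylsilyl)oxy]-2-methyl-3-(nitromethyl)-2-[3-(phenylsulfanyl)propanoyl]pentanoate | CC(C)(C)[Si](c1ccccc1)(c1ccccc1)OCC[C@@H](C[N+](=O)[O-])[C@@](C)(C(=O)OC)C(=O)CCSc1ccccc1
F3 | step 4 | methyl (2R,3R)-5-[(tert-butyldiphenylsilyl)oxy]-2-methyl-3-(nitromethyl)-2-[3-(phenylsulfinyl)propanoyl]pentanoate (mixture at sulfur) | CC(C)(C)[Si](c1ccccc1)(c1ccccc1)OCC[C@@H](C[N+](=O)[O-])[C@@](C)(C(=O)OC)C(=O)CCS(=O)c1ccccc1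
F4 | step 24 | methyl (2E)-4-[(1S,5S,6S)-5-acetoxy-6-{(1S,4Z)-6-[(4-methoxybenzyl)oxy]-4-methyl-1-(propanoyloxy)hex-4-en-1-yl}-2,6-dimethylcyclohex-2-en-1-yl]-2-methyl-3-(4,4,5,5-tetramethyl-1,3,2-dioxaborolan-2-yl)but-2-enoate (boron cis to the ester) | COC(=O)/C(C)=C(B1OC(C)(C)C(C)(C)O1)/C[C@H]2C(C)=CC[C@H](OC(C)=O)[C@]2(C)[C@@H](OC(=O)CC)CC/C(C)=C\COCc1ccc(OC)cc1
F5 | step 24 | methyl (2E)-4-[(1S,5S,6S)-5-acetoxy-6-{(1S,4Z)-6-hydroxy-4-methyl-1-(propanoyloxy)hex-4-en-1-yl}-2,6-dimethylcyclohex-2-en-1-yl]-2-methyl-3-(4,4,5,5-tetramethyl-1,3,2-dioxaborolan-2-yl)but-2-enoate | COC(=O)/C(C)=C(B1OC(C)(C)C(C)(C)O1)/C[C@H]2C(C)=CC[C@H](OC(C)=O)[C@]2(C)[C@@H](OC(=O)CC)CC/C(C)=C\CO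
F6 | step 24 | methyl (2E)-4-[(1S,5S,6S)-5-acetoxy-2,6-dimethyl-6-{(1S,4Z)-4-methyl-6-oxo-1-(propanoyloxy)hex-4-en-1-yl}cyclohex-2-en-1-yl]-2-methyl-3-(4,4,5,5-tetramethyl-1,3,2-dioxaborolan-2-yl)but-2-enoate | COC(=O)/C(C)=C(B1OC(C)(C)C(C)(C)O1)/C[C@H]2C(C)=CC[C@H](OC(C)=O)[C@]2(C)[C@@H](OC(=O)CC)CC/C(C)=C\C=O
F7 | step 15 | (1S,4Z)-1-[(1S,2S,6S)-2-{2-[(tert-butyldiphenylsilyl)oxy]ethyl}-1,3-dimethyl-6-[(triethylsilyl)oxy]cyclohex-3-en-1-yl]-6-[(4-methoxybenzyl)oxy]-4-methylhex-4-en-1-ol | CC(C)(C)[Si](c1ccccc1)(c1ccccc1)OCC[C@H]1C(C)=CC[C@H](O[Si](CC)(CC)CC)[C@]1(C)[C@@H](O)CC/C(C)=C\COCc1ccc(OC)cc1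
F8 | step 15 | (1S,4Z)-1-[(1S,2S,6S)-2-{2-[(tert-butyldiphenylsilyl)oxy]ethyl}-1,3-dimethyl-6-[(triethylsilyl)oxy]cyclohex-3-en-1-yl]-6-[(4-methoxybenzyl)oxy]-4-methylhex-4-en-1-yl propanoate | CC(C)(C)[Si](c1ccccc1)(c1ccccc1)OCC[C@H]1C(C)=CC[C@H](O[Si](CC)(CC)CC)[C@]1(C)[C@@H](OC(=O)CC)CC/C(C)=C\COCc1ccc(OC)cc1
F9 | step 15 | (1S,4Z)-1-[(1R,2S,6S)-2-{2-[(tert-butyldiphenylsilyl)oxy]ethyl}-6-hydroxy-1,3-dimethylcyclohex-3-en-1-yl]-6-[(4-methoxybenzyl)oxy]-4-methylhex-4-en-1-yl propanoate | CC(C)(C)[Si](c1ccccc1)(c1ccccc1)OCC[C@H]1C(C)=CC[C@H](O)[C@]1(C)[C@@H](OC(=O)CC)CC/C(C)=C\COCc1ccc(OC)cc1
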